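An equivalent of partner is the unit I counted in: substrate takes one partner to become single product, single product one more to become double product, and double product and tris adduct one more each on the way to tetra adduct, while the capture agent takes single product and spends no partner.

in all of them: substrate 1.4 M

| charge | partner | capture agent | remark | time |
|---|---|---|---|---|
| green | 1.5 equiv | 0.070 M | run made earlier |  |
| flask | 1.10 equiv | 0.0700 M |  | 4.0 h |

- green (time / h: substrate / %, single product / %): 0.167: 37.9, 56.0; 0.500: 12.9, 70.4; 0.833: 6.0, 70.3; 1.33: 2.8, 67.1; 2.00: 1.2, 62.2; 2.50: 1.1, 60.2; 3.00: 0.7, 58.0

(standard deviation of a reading: 0.3 percentage points)

- amount of substrate at 4.0 h, in percent of the substrate charged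
- amount of single product at 4.0 h, in percent of the substrate charged
- amount of double product at 4.0 h, in percent of the substrate charged
- amount of tris adduct at 4.0 h, in percent of the substrate charged

- steps thought possible: substrate + partner -> single product + released group; partner + double product -> tris adduct + released group; single product + capture agent -> trapped intermediate; partner + tris adduct -> tetra adduct + released group; partner + single product -> double product + released group

**Selectivity read.** I assumed that capture in the green run was over by 0.833 h, so that substrate and single product were then competing for the same partner. Between that reading and 2.00 h, the logarithmic fall of single product, with substrate's feed added back, divided by that of substrate, reads as a selectivity factor of 0.117.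

**Peak share.** I folded this with the capture agent's charge, 5.00% of the substrate, into one number, the peak share 71.5%: my estimate of the top of the single-product curve, in percent of the substrate charged, which is the selectivity raised to its own value over one minus itself, times what capture leaves. That top costs 1.07 equivalents of partner, and this flask's 1.10 equiv lies just beyond it, so I put single product at the peak share. The partner budget then puts my stop figure for substrate at 6.76% and for double product at 16.8%.

**Clock test.** One number has no clock. The green run's first reading reads as 5.22 h⁻¹ for substrate's step at this charge, so I reckoned the last partner in this flask to fall at about 0.790 h⁻¹, a half-life of 0.878 h, shorter than the 4.0 h allowed, and I took this flask to stand near its stop figures by then. The readings gave me no figure for tris adduct.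

The forecast gave substrate 8.2%, above my stop figure, single product 70%, double product 16% and tris adduct 0.6%, saying “starved of partner it should stay below about 2%”.

The flask gave substrate 8.14%, single product 70.3%, double product 16.0% and tris adduct 0.169%.

    substrate + partner → single product + released group (k = 0.0620 L mol⁻¹ min⁻¹)
    partner + double product → tris adduct + released group (k = 0.00210 L mol⁻¹ min⁻¹)
    single product + capture agent → trapped intermediate (k = 0.0690 L mol⁻¹ min⁻¹)
    partner + tris adduct → tetra adduct + released group (k = 0.160 L mol⁻¹ min⁻¹)
    partner + single product → double product + released group (k = 0.00760 L mol⁻¹ min⁻¹)

**Neighbour flask.** Single product in this flask stood 1.2 percentage points below the peak share, with 0.60% of the partner charge still left at 4.00 h. The neighbour charged with 1.90 equiv of partner lies far beyond the 1.07 equivalents that the top costs, so the same reckoning places it well down the falling side of the curve. Its substrate stood at 0.0124%, its single product at 35.7%, half the peak share, and its double product at 50.6%.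

The earlier runs and the new flask were computed on assumed constants.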